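The data were generated by integration for substances that don't exist; the scatter is artificial.

I decide to draw J as one plain curve and read the runs as distances from it.

| flask | J | X | remark | time |
|---|---|---|---|---|
| amber | 0.20 M | 0.33 M | run made earlier |  |
| grey | 0.20 M | 0.58 M | run made earlier |  |
| violet | 0.20 M | 0.78 M | run made earlier |  |
| theta | 0.20 M | 0.360 M |  | 6.0 h |
| beta | 0.20 M | 1.10 M |  | 6.0 h |

- amber (time / h: Z / %, J / %, L / %): 1.50: 15.0, 82.9, 0.4; 3.00: 24.3, 74.4, 2.2; 5.00: 32.4, 66.6, 2.5; 6.00: 31.6, 62.8, 0
- grey (time / h: Z / %, J / %, L / %): 1.50: 13.6, 85.3, 0.9; 3.00: 25.3, 72.9, 0.6; 5.00: 32.1, 66.2, 0.4; 6.00: 34.4, 62.6, 1.1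
- violet (time / h: Z / %, J / %, L / %): 0.500: 4.9, 94.0, 0; 1.00: 11.4, 90.3, 0.5; 2.50: 22.2, 75.8, 0.3; 6.00: 35.9, 65.9, 1.5

(scatter of a reading: 1 percentage point)

- which of these there is most of at the end, counted by the J in it, theta (L / Z / J)
- which of these there is most of at the end, counted by the J in it, beta (L / Z / J)
- how much there is at the end of the one of these that leads, in percent of the J charged: theta
- how much there is at the end of the one of these that leads, in percent of the J charged: beta

- steps thought possible: J <-> L + Q; X + L -> Z; 2 X -> E

I take the first firm reading of J in each run, convert it to a first-order rate, and average the three: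

k = mean of ln(J charged / J left) / time = 0.111 /h

T = ln(2) / k = 6.24 h

T is the starting half-life: the time J would take to halve if it kept this opening first-order rate and none came back. That line is the zero of my scale.

Line at 3.00 h: 71.7%

Amber and grey read 74.4% and 72.9% there, so J is still close to the line.

Line at 5.00 h: 57.4%

Amber and grey read 66.6% and 66.2%, so J now stands above the line. Grey loses 12 percentage points in the 1.50 h up to 3.00 h, then 6.7 points in the next 2.00 h, then 3.6 points in the last hour, so the slope in grey is already lower after 3.00 h.

Line at 6.0 h: 51.4%

Mean J of the three runs at that time: 63.8%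

Distance above the line: 12 points

The three end readings lie within 3.3 points of each other, so I carry this mean to theta and to beta, though beta has more X than violet. J leads in both, because 63.8% in J leaves less than that for Z and L together.

The forecast also names J, with 64% for theta and 63% for beta. It holds that “extra X buys little”. My figure agrees with it on theta and lies one point from it on beta.

    J ⇌ L + Q (K = 9.90 × 10⁻⁴ M, k = 0.00193 /min)
    X + L → Z (k = 5.38 /M/min)
    2 X → E (k = 0.0481 /M/min)

J leads at 64.5% in theta and 63.1% in beta, close to the mean of three readings, the cheapest route there. Beta ends 12 points above the line. The neighbouring flask is beta charged with 0.050 M of J. With the same T, its line also stands at 51.4%. It ends with J at 53.8% and Z at 45.6%, 2.4 points above the line, which is closer than beta. Its Q stands at 0.0231 M, against 0.0738 M in beta.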